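The earlier runs and the new flask stem from a simulated flask from invented constants; scatter was added.

**One-step world.** In a one-step world, starting material and partner give target and stop, so the share of target in target plus over-reaction product, the selectivity, stands at 100%. In south-west over-reaction product appears as well, and the share reads 85.9% at 8.00 min and 47.2% at 90.0 min.

| flask | starting material | partner | second substrate | protic impurity | remark | time |
|---|---|---|---|---|---|---|
| north-west | 0.050 M | 0.125 M | 0.050 M | 0.010 M | run made earlier |  |
| east | 0.050 M | 0.17 M | 0.050 M | 0.010 M | run made earlier |  |
| south-west | 0.050 M | 0.28 M | 0.050 M | 0.010 M | run made earlier |  |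
| north-east | 0.050 M | 0.125 M | 0.025 M | 0.010 M | run made earlier |  |
| red | 0.050 M | 0.125 M (fed, over 1.60 h) | 0.0500 M | 0.0100 M | a stirred flask in which partner is dosed at a steady rate over 1.60 h without added volume, worked up at 2.0 h | 2.0 h |
| green | 0.050 M | 0.125 M | 0.0500 M | 0.0100 M | a single well-mixed tank run continuously and read at steady state, 2.0 h in it on average |  |
| ochre | 0.050 M | 0.125 M | 0.0500 M | 0.0100 M | plug flow through a tube for 2.0 h, no back-mixing | 2.0 h |
| blue | 0.050 M | 0.125 M | 0.0500 M | 0.0100 M | everything together in a closed stirred flask, run for 2.0 h | 2.0 h |

| run | time / min | target / % | over-reaction product / % |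
|---|---|---|---|
| north-west | 10.0 | 3.6 | 0.2 |
| north-west | 25.0 | 4.9 | 0 |
| north-west | 50.0 | 11.2 | 1.0 |
| north-west | 80.0 | 14.0 | 2.4 |
| east | 8.00 | 2.0 | 0 |
| east | 20.0 | 5.3 | 1.4 |
| east | 40.0 | 12.6 | 2.8 |
| east | 90.0 | 15.7 | 9.0 |
| south-west | 8.00 | 5.5 | 0.9 |
| south-west | 20.0 | 12.1 | 2.6 |
| south-west | 40.0 | 15.1 | 5.5 |
| south-west | 90.0 | 20.0 | 22.4 |
| north-east | 8.00 | 2.0 | 2.5 |
| north-east | 20.0 | 5.1 | 0.9 |
| north-east | 40.0 | 10.6 | 1.0 |
| north-east | 90.0 | 15.3 | 4.4 |

(scatter of a reading: 1 percentage point)

- the stated concentrations are those of everything mixed, before any reaction; amounts are the same in each set-up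
- the feed brings no volume worth counting
- the earlier runs were made in a closed, stirred flask
- a reading or a percentage of target counts all its forms, free or not

- the set-up with the highest share of target in all that became target or over-reaction product, at the outlet or at the end ("none" if the first two lie within 2 percentage points) (red / green / ochre / blue / none)
- share of target in all that became target or over-reaction product, at the outlet or at the end, red
- share of target in all that became target or over-reaction product, at the outlet or at the end, green
- share of target in all that became target or over-reaction product, at the outlet or at the end, ochre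
- share of target in all that became target or over-reaction product, at the outlet or at the end, blue

**Partner exposure.** We follow the partner exposure: c partner as charged, summed over time, with nothing subtracted for use. North-west at 50.0 min has 6.25 M·min and south-west at 20.0 min has 5.60 M·min, and they read 11.2% and 12.1% target, close for a scatter of 1 percentage point.

**Two extremes.** A feed given in a moment is blue. A feed stretched over the whole time gives 0.5 of blue's exposure, since c partner climbs in a straight line. Red feeds for 1.60 h and then stands until 2.0 h, so it lies between them: red's partner exposure over blue's is 0.600, the exposure ratio. Red at its end should therefore resemble blue at 1.20 h.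

**Our reckoning.** Blue's exposure is 15.0 M·min, and east at 90.0 min has 15.3 M·min with a share of 63.6%, which we take for blue. Plug flow repeats blue's history parcel by parcel, so ochre goes with it. Red's exposure is 9.00 M·min, and north-west at 80.0 min has 10.0 M·min and reads a share of 85.4%, with a scatter of 1 point on each of its two readings, which we take for red. The tank mixes ages around an average of 2.0 h, and we place green below blue.

**The forecast.** It names red, with 89% for red, 72.5% for green, 81.5% for ochre and 81.5% for blue: “So low partner favours target, and dosing should win.” Our blue share is lower than the forecast's.

**The result.** The best is red: red 80.3%, green 59.3%, ochre 68.3%, blue 68.3%.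

    starting material + partner → target (k = 1.60 M⁻¹ h⁻¹)
    second substrate + partner → second product (k = 2.20 M⁻¹ h⁻¹)
    partner + protic impurity → quenched reagent (k = 33.0 M⁻¹ h⁻¹)
    partner + target → over-reaction product (k = 16.0 M⁻¹ h⁻¹)
    starting material + target ⇌ idle adduct, settled at all times (K = 88.0 M⁻¹)

**What to watch.** Red's end falls between blue's states, as the ratio 0.600 placed it: starting material 73.1%, against 75.6% at 1.00 h and 63.0% at 2.00 h, and share 80.3%, against 82.8% and 68.3%. The neighbour with 0.085 M starting material has red's feed and the same ratio; it keeps 72% of its starting material unbound, yet its share is 86.9%. At 1.31 h in red, the half-life of starting material by the target path is 5.2 h, longer than the 2.0 h of the run. Red ends with 73% of its starting material unbound.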